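**Strategy.** Acredinone A hides a twofold symmetry: ring A (C3a–C7a, the benzo ring of the indenone) and ring B on C2 carry the same hydroxy, methyl and methoxy pattern, and C3 and the ketone carbon C8 each bear a 2,6-dimethoxyphenyl group. Cutting the C2–C3 bond and returning the C1 oxygen to C3 therefore leads to the symmetric bis(2-aroylaryl)acetylene 17, whose alkyne carbons are C1 and C2. One acid-mediated carbonyl–alkyne metathesis closes the five-membered ring and delivers the target without further steps. Tolane 17 comes from a directed-metalation-derived iodosalicylaldehyde by double Sonogashira coupling, twofold aryllithium addition and oxidation.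

Key step: step 8

Remark: indenone numbering is used (C1 ring carbonyl, C2, C3, ring A = C3a–C7a, ring B = aryl group on C2, C8 = benzophenone carbonyl). 2,5-Dimethoxy-4-methylbenzaldehyde 1, which already holds the full substituent pattern of rings A and B except the alkyne carbon, is assumed to be purchasable.

**Step 1**
Reactants: 1 2,5-dimethoxy-4-methylbenzaldehyde
Product: 5 2-iodo-3,6-dimethoxy-4-methylbenzaldehyde, via lithium amino alkoxide 2 (not isolated), via ring-lithiated amino alkoxide 3 (not isolated), via ring-iodinated amino alkoxide 4 (not isolated)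
Conditions: Me2NCH2CH2NHMe, n-BuLi, THF, −20 °C; n-BuLi (3 equiv), −20 °C; I2, −78 °C to rt; H2O
Reagents that add atoms: iodine, [I][I]
Why: Comins-type directed ortho-metalation, in which the lithium α-amino alkoxide formed in the flask masks the aldehyde and, together with the C5 methoxy group, should direct butyllithium to the one ring position lying between two directing groups; iodine quench and hydrolysis of the aminal return the aldehyde.

**Step 2**
Reactants: 5 2-iodo-3,6-dimethoxy-4-methylbenzaldehyde
Product: 7 6-hydroxy-2-iodo-3-methoxy-4-methylbenzaldehyde, via aryloxydichloroborane 6 (not isolated)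
Conditions: BCl3 (1.2 equiv), CH2Cl2, −78 to 0 °C; H2O
Reagents that add atoms: none
Why: Chelation-controlled ether cleavage, in which BCl3 bound to the formyl oxygen should cleave only the methyl ether ortho to the aldehyde and leave the non-chelating methoxy group next to iodine.

**Step 3**
Reactants: 7 6-hydroxy-2-iodo-3-methoxy-4-methylbenzaldehyde
Product: 8 2-iodo-3-methoxy-6-(methoxymethoxy)-4-methylbenzaldehyde
Conditions: MOMCl, iPr2NEt, CH2Cl2, 0 °C to rt
Reagents that add atoms: chloromethyl methyl ether, COCCl
Why: Base-mediated O-alkylation of the phenol with an α-chloro ether (methoxymethyl protection), needed because a free electron-rich phenol would not survive the aryllithium addition and the oxidation that follow.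

**Step 4**
Reactants: 8 2-iodo-3-methoxy-6-(methoxymethoxy)-4-methylbenzaldehyde (2 equiv), 9 trimethylsilylacetylene (1 equiv)
Product: 12 2,2′-(ethyne-1,2-diyl)bis[3-methoxy-6-(methoxymethoxy)-4-methylbenzaldehyde], via aryl silylalkyne 10 (not isolated), via terminal arylalkyne 11 (not isolated)
Conditions: PdCl2(PPh3)2 (6 mol %), CuI (10 mol %), DBU (6 equiv), H2O (0.4 equiv), MeCN, 60 °C
Reagents that add atoms: none
Why: One-pot twofold Sonogashira coupling, in which the first coupling gives the aryl silylalkyne, DBU and water cleave the C–Si bond in the flask, and the terminal alkyne couples with the second equivalent of aryl iodide while its low stationary concentration limits oxidative homocoupling.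

**Step 5**
Reactants: 12 2,2′-(ethyne-1,2-diyl)bis[3-methoxy-6-(methoxymethoxy)-4-methylbenzaldehyde], 13 1,3-dimethoxybenzene
Product: 15 ethyne-1,2-diylbis{[3-methoxy-6-(methoxymethoxy)-4-methyl-2,1-phenylene]}bis[(2,6-dimethoxyphenyl)methanol] (diastereomer mixture), via 2,6-dimethoxyphenyllithium 14 (not isolated)
Conditions: 13 (3 equiv), n-BuLi (2.8 equiv), THF, 0 °C to rt; then 12, −78 to 0 °C; H2O
Reagents that add atoms: none
Why: Ortho-lithiation of 1,3-dimethoxybenzene between its two methoxy groups and 1,2-addition of the aryllithium to both aldehydes; the two new carbinol stereocentres form without control (meso and racemic diastereomers), which is harmless because step 6 removes them.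

**Step 6**
Reactants: 15 bis-carbinol (diastereomer mixture)
Product: 16 1,2-bis[2-(2,6-dimethoxybenzoyl)-6-methoxy-3-(methoxymethoxy)-5-methylphenyl]ethyne
Conditions: Dess–Martin periodinane (3 equiv), NaHCO3, CH2Cl2, 0 °C to rt
Reagents that add atoms: none
Why: Dess–Martin oxidation of the two secondary diaryl carbinols to diaryl ketones under buffered conditions that should leave the acetal protecting groups, the electron-rich arenes and the alkyne untouched.

**Step 7**
Reactants: 16 1,2-bis[2-(2,6-dimethoxybenzoyl)-6-methoxy-3-(methoxymethoxy)-5-methylphenyl]ethyne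
Product: 17 1,2-bis[2-(2,6-dimethoxybenzoyl)-3-hydroxy-6-methoxy-5-methylphenyl]ethyne
Conditions: HCl (1.25 M in MeOH), CH2Cl2, 0 °C to rt
Reagents that add atoms: none
Why: Acid-catalysed transacetalisation of the two aryl methoxymethyl ethers with methanol, made easy by the neighbouring carbonyl groups and mild enough not to protonate the diarylalkyne.

**Step 8**
Reactants: 17 1,2-bis[2-(2,6-dimethoxybenzoyl)-3-hydroxy-6-methoxy-5-methylphenyl]ethyne
Product: 18 Acredinone A
Conditions: TfOH (3 equiv), ClCH2CH2Cl, 0 °C to rt
Reagents that add atoms: none
Why: TfOH protonates the hydrogen-bonded diaryl ketone of one half of 17, the alkyne adds through its distal carbon C2 to the carbenium-like C3, the charge building at C1 is taken up by the C3 hydroxyl oxygen, and heterolysis of the C3–O bond then gives the O-protonated indenone, a stepwise [2+2]/retro-[2+2] on the protonated manifold that needs neither a free bridged oxetene nor an in-ring vinyl cation. The closest known reaction type is the Brønsted-acid-promoted intramolecular carbonyl–alkyne metathesis of 2-alkynylaryl ketones to 2,3-disubstituted indenones. The single new ring (C1, C2, C3, C3a, C7a) closes 5-endo-dig with respect to the alkyne and exo-trig with respect to the carbonyl group, and no stereocentre is formed. The step needs C-attack of the alkyne on the carbonyl carbon instead of O-attack of the ketone on the alkyne (benzopyrylium salt); full protonation of the ketone by a superacid, with no alkyne-activating metal present, should suppress the nucleophilicity of the oxygen, while the 2,6-dimethoxyphenyl and ortho-hydroxyaryl groups stabilise the positive charge at C3. Site selectivity is not needed because the twofold symmetry makes both ketones and both alkyne carbons equivalent, and the untouched ketone becomes the C8 benzoyl group on ring B.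

**Compound list**
1 | 2,5-dimethoxy-4-methylbenzaldehyde | COc1cc(C)c(OC)cc1C=O | starting material
2 | lithium α-amino alkoxide of 1 with N,N,N′-trimethylethylenediamine (formed in the flask) | COc1cc(C)c(OC)cc1C(O[Li])N(C)CCN(C)C | intermediate
3 | ring-lithiated amino alkoxide, lithium between the aminal carbon and the methoxy group (formed in the flask) | COc1cc(C)c(OC)c([Li])c1C(O[Li])N(C)CCN(C)C | intermediate
4 | ring-iodinated amino alkoxide (formed in the flask) | COc1cc(C)c(OC)c(I)c1C(O[Li])N(C)CCN(C)C | intermediate
5 | 2-iodo-3,6-dimethoxy-4-methylbenzaldehyde | COc1cc(C)c(OC)c(I)c1C=O | intermediate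
6 | dichloro(2-formyl-3-iodo-4-methoxy-5-methylphenoxy)borane (formed in the flask) | COc1c(C)cc(OB(Cl)Cl)c(C=O)c1I | intermediate
7 | 6-hydroxy-2-iodo-3-methoxy-4-methylbenzaldehyde | COc1c(C)cc(O)c(C=O)c1I | intermediate
8 | 2-iodo-3-methoxy-6-(methoxymethoxy)-4-methylbenzaldehyde | COCOc1cc(C)c(OC)c(I)c1C=O | intermediate
9 | trimethylsilylacetylene | C#C[Si](C)(C)C | starting material
10 | 3-methoxy-6-(methoxymethoxy)-4-methyl-2-[(trimethylsilyl)ethynyl]benzaldehyde (formed in the flask) | COCOc1cc(C)c(OC)c(C#C[Si](C)(C)C)c1C=O | intermediate
11 | 2-ethynyl-3-methoxy-6-(methoxymethoxy)-4-methylbenzaldehyde (formed in the flask) | COCOc1cc(C)c(OC)c(C#C)c1C=O | intermediate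
12 | 2,2′-(ethyne-1,2-diyl)bis[3-methoxy-6-(methoxymethoxy)-4-methylbenzaldehyde] | COCOc1cc(C)c(OC)c(C#Cc2c(OC)c(C)cc(OCOC)c2C=O)c1C=O | intermediate
13 | 1,3-dimethoxybenzene | COc1cccc(OC)c1 | starting material
14 | 2,6-dimethoxyphenyllithium (formed in the flask) | COc1cccc(OC)c1[Li] | intermediate
15 | ethyne-1,2-diylbis{[3-methoxy-6-(methoxymethoxy)-4-methyl-2,1-phenylene]}bis[(2,6-dimethoxyphenyl)methanol], carbinol centres unassigned (meso and racemic mixture) | COCOc1cc(C)c(OC)c(C#Cc2c(OC)c(C)cc(OCOC)c2C(O)c2c(OC)cccc2OC)c1C(O)c1c(OC)cccc1OC | intermediate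
16 | 1,2-bis[2-(2,6-dimethoxybenzoyl)-6-methoxy-3-(methoxymethoxy)-5-methylphenyl]ethyne | COCOc1cc(C)c(OC)c(C#Cc2c(OC)c(C)cc(OCOC)c2C(=O)c2c(OC)cccc2OC)c1C(=O)c1c(OC)cccc1OC | intermediate
17 | 1,2-bis[2-(2,6-dimethoxybenzoyl)-3-hydroxy-6-methoxy-5-methylphenyl]ethyne | COc1cccc(OC)c1C(=O)c1c(O)cc(C)c(OC)c1C#Cc1c(OC)c(C)cc(O)c1C(=O)c1c(OC)cccc1OC | intermediate
18 | Acredinone A (no stereocentres) | COc1cccc(OC)c1C(=O)c1c(O)cc(C)c(OC)c1C1=C(c2c(OC)cccc2OC)c2c(O)cc(C)c(OC)c2C1=O | target

**Total step count:** 8
**Longest linear sequence:** 8 steps (1 → 5 → 7 → 8 → 12 → 15 → 16 → 17 → 18)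

**Steps most likely to fail**

Step 8. Attack of the ketone oxygen on the protonated alkyne (benzopyrylium formation) or acid-induced loss of a 2,6-dimethoxybenzoyl group by ipso-protonation may outrun C–C bond formation. The fallback sets out from 17 and separates oxygen transfer from ring closure. Hydration of the alkyne (Ph3PAuCl and AgOTf in catalytic amounts, H2O, dioxane, 80 °C) should give the aryl benzyl ketone 1,2-bis[2-(2,6-dimethoxybenzoyl)-3-hydroxy-6-methoxy-5-methylphenyl]ethan-1-one F1. The symmetry of 17 allows only one constitution for this ketone, whichever alkyne carbon receives the oxygen. Acid-mediated intramolecular aldol condensation (p-TsOH, toluene, reflux with water removal) of the methylene group onto the neighbouring diaryl ketone, the classical cyclodehydration of 2-(arylacetyl)benzophenones to 2,3-diarylindenones, then returns to the route at 18.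

Step 4. Oxidative homocoupling of the liberated terminal alkyne, or copper- and base-promoted addition of water across the aldehyde–alkyne pair, may consume material before the second coupling. The fallback sets out from 8 and replaces the copper acetylide chemistry by a twofold Stille coupling with bis(tributylstannyl)acetylene (0.5 equiv, Pd(PPh3)4, toluene, 100 °C). This is neutral, copper-free and water-free, and it returns to the route directly at 12; no new compound arises on the way (F0).

Step 1. Incomplete lithiation, lithiation at the position next to the methyl group, or addition of butyllithium to the masked aldehyde may erode the yield. The fallback sets out from 1 and changes the directing group. Reduction (NaBH4, MeOH, 0 °C) should give (2,5-dimethoxy-4-methylphenyl)methanol F2. Alkoxide-directed ortho-lithiation (n-BuLi, 2.2 equiv, Et2O–hexane, 0 °C to rt) between the CH2OLi and methoxy groups, followed by iodine quench, should give (2-iodo-3,6-dimethoxy-4-methylphenyl)methanol F3. Benzylic oxidation (MnO2, CH2Cl2, rt) returns to the route at 5.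

**Further compounds**
F1 | step 8 | 1,2-bis[2-(2,6-dimethoxybenzoyl)-3-hydroxy-6-methoxy-5-methylphenyl]ethan-1-one | COc1cccc(OC)c1C(=O)c1c(O)cc(C)c(OC)c1C(=O)Cc1c(OC)c(C)cc(O)c1C(=O)c1c(OC)cccc1OC
F0 | step 4 | none | none
F2 | step 1 | (2,5-dimethoxy-4-methylphenyl)methanol | COc1cc(C)c(OC)cc1CO
F3 | step 1 | (2-iodo-3,6-dimethoxy-4-methylphenyl)methanol | COc1cc(C)c(OC)c(I)c1CO
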